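**Strategy.** The route rests on cutting the O1–C7a bond of the lactone (benzofuran-2(3H)-one numbering; ring A is the benzene ring, ring B the five-membered lactone). O1 sits on C7a, directly ortho to C3a, and C3a carries the C3 benzylidene/C2 carboxyl unit. The carboxyl group of a (Z)-2-aryl-3-phenylacrylic acid can therefore hand its own oxygen to the lone C7a–H bond of ring A. One palladium-catalysed C–H activation/C–O cyclisation closes ring B and installs the fourth ring oxygen, so ring A needs only its C4, C6 and C7 oxygens beforehand. The precursor is acid 13, with the catechol masked as two MOM ethers and the alkene geometry already fixed.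

Key step: step 9

Remark: the target alkene is Z (benzylidene phenyl on the side of the C2 carbonyl). The same spatial arrangement is called E in stannane 11 only because tin outranks the ester carbon.

**Route**

Step 1
Reactants: 1 2-hydroxy-4-methoxybenzaldehyde
Product: 3 4-methoxybenzene-1,2-diol, via aryl formate 2 (not isolated)
Conditions: H2O2 (30% aq, 1.2 equiv), NaOH (1.0 equiv), H2O/THF, 0 °C to rt, under argon
Reagents that add atoms: hydrogen peroxide, OO
Why: Dakin oxidation, in which hydroperoxide adds to the formyl group of the ortho-hydroxy aldehyde, the electron-rich aryl group migrates to oxygen, and the aryl formate 2 is hydrolysed in the same basic medium.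

Step 2
Reactants: 3 4-methoxybenzene-1,2-diol
Product: 4 4-methoxy-1,2-bis(methoxymethoxy)benzene
Conditions: NaH (2.4 equiv), MOMCl (2.4 equiv), DMF, 0 °C to rt
Reagents that add atoms: chloromethyl methyl ether, COCCl
Why: Double Williamson etherification of the catechol dianion with the reactive α-chloro ether, giving acetals that direct the next lithiation and later leave under mild anhydrous acid.

Step 3
Reactants: 4 4-methoxy-1,2-bis(methoxymethoxy)benzene; 5 3-phenylpropanal
Product: 7 rac-1-[6-methoxy-2,3-bis(methoxymethoxy)phenyl]-3-phenylpropan-1-ol, via aryllithium 6 (not isolated)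
Conditions: n-BuLi (1.1 equiv), TMEDA, THF, 0 °C; then 5, −78 °C to 0 °C; then H2O
Reagents that add atoms: none
Why: Directed ortho-metalation at the ring carbon flanked by a methoxymethoxy and the methoxy group (the doubly coordinated, most acidic site), then 1,2-addition of the aryllithium to the aldehyde; the carbinol stereocentre forms as a racemate and is erased in step 4.

Step 4
Reactants: 7 rac-1-[6-methoxy-2,3-bis(methoxymethoxy)phenyl]-3-phenylpropan-1-ol
Product: 8 1-[6-methoxy-2,3-bis(methoxymethoxy)phenyl]-3-phenylpropan-1-one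
Conditions: IBX (1.5 equiv), DMSO, rt
Reagents that add atoms: none
Why: Oxidation of the secondary benzylic alcohol by the pentavalent iodine reagent under neutral conditions, which leave the MOM acetals intact.

Step 5
Reactants: 8 1-[6-methoxy-2,3-bis(methoxymethoxy)phenyl]-3-phenylpropan-1-one
Product: 9 1-[3-iodo-2-methoxy-5,6-bis(methoxymethoxy)phenyl]-3-phenylpropan-1-one
Conditions: NIS (1.1 equiv), TFA (10 mol%), MeCN, 0 °C to rt, dark
Reagents that add atoms: N-iodosuccinimide, O=C1CCC(=O)N1I
Why: Electrophilic aromatic iodination, where the ring carbon ortho to the methoxy and para to a methoxymethoxy group (only meta to the acyl group) is the more nucleophilic of the two free positions, the other being para to the acyl group and activated by a single ortho oxygen.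

Step 6
Reactants: 10 ethyl 3-phenylprop-2-ynoate
Product: 11 ethyl (E)-3-phenyl-2-(tributylstannyl)prop-2-enoate
Conditions: Bu3SnH (1.05 equiv), Pd(PPh3)4 (2 mol%), THF, 0 °C to rt
Reagents that add atoms: tributyltin hydride, CCCC[SnH](CCCC)CCCC
Why: Hydrostannation catalysed by zerovalent palladium, a syn addition that puts hydrogen on the β-carbon and tin on the α-carbon of the alkynoate, so phenyl ends up cis to the ester, which is the geometry of the target alkene.

Step 7
Reactants: 9 1-[3-iodo-2-methoxy-5,6-bis(methoxymethoxy)phenyl]-3-phenylpropan-1-one; 11 ethyl (E)-3-phenyl-2-(tributylstannyl)prop-2-enoate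
Product: 12 ethyl (Z)-2-[2-methoxy-4,5-bis(methoxymethoxy)-3-(3-phenylpropanoyl)phenyl]-3-phenylprop-2-enoate
Conditions: Pd(PPh3)4 (10 mol%), CuI (20 mol%), CsF (2 equiv), DMF, 45 °C
Reagents that add atoms: none
Why: Stille coupling, in which oxidative addition to the aryl iodide, copper- and fluoride-assisted transmetalation of the alkenylstannane and reductive elimination all retain the alkene geometry, so phenyl stays cis to the ester.

Step 8
Reactants: 12 ethyl (Z)-2-[2-methoxy-4,5-bis(methoxymethoxy)-3-(3-phenylpropanoyl)phenyl]-3-phenylprop-2-enoate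
Product: 13 (Z)-2-[2-methoxy-4,5-bis(methoxymethoxy)-3-(3-phenylpropanoyl)phenyl]-3-phenylprop-2-enoic acid
Conditions: LiOH·H2O (5 equiv), THF/MeOH/H2O, 40 °C; then 1 M HCl to pH 4, 0 °C
Reagents that add atoms: lithium hydroxide, [Li+].[OH-]
Why: Saponification of the ethyl ester by acyl substitution with hydroxide, conditions under which the ketone, the MOM acetals and the trisubstituted alkene have no pathway for change.

Step 9
Reactants: 13 (Z)-2-[2-methoxy-4,5-bis(methoxymethoxy)-3-(3-phenylpropanoyl)phenyl]-3-phenylprop-2-enoic acid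
Product: 14 (Z)-3-benzylidene-4-methoxy-6,7-bis(methoxymethoxy)-5-(3-phenylpropanoyl)-1-benzofuran-2(3H)-one
Conditions: Pd(OAc)2 (10 mol%), N-acetylglycine (20 mol%), PhI(OAc)2 (1.5 equiv), KOAc (2 equiv), t-BuOH, 80 °C
Reagents that add atoms: none
Why: The carboxylate of 13 binds Pd(OAc)2, acetate-assisted concerted metalation–deprotonation at the future C7a–H (the only hydrogen on ring A) gives a six-membered C,O-palladacycle of divalent palladium, PhI(OAc)2 oxidises it to tetravalent palladium, and C–O reductive elimination forms the O1–C7a bond and returns divalent palladium. The closest known reaction type is the Pd(OAc)2/PhI(OAc)2 carboxylate-directed C–H activation/C–O cyclisation of α,α-disubstituted arylacetic acids to benzofuran-2(3H)-ones; in 13 the sp2 α-carbon restricts rotation and holds the carboxylate beside the C–H bond, as the quaternary centre does in those cases. Ring B closes by aryl C–O reductive elimination from the six-membered palladacycle, formally a 5-exo-trig attack of the carboxylate oxygen on the metalated ring carbon. No stereocentre is formed, and the Z alkene set in steps 6 and 7 takes no part in any bond change, so it should be carried through. The step needs site selectivity against the ortho C–H bonds of the benzylidene phenyl, which lies cis to the carboxylate: those would require a seven-membered palladacycle on a less electron-rich ring, while on ring A the other ortho position carries the C4 methoxy and the ketone has no ortho hydrogen for a rival metalation. KOAc buffers the acetic acid formed so that the MOM ethers survive, and N-acetylglycine acts as the internal base that should speed metalation at this flanked position.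

Step 10
Reactants: 14 (Z)-3-benzylidene-4-methoxy-6,7-bis(methoxymethoxy)-5-(3-phenylpropanoyl)-1-benzofuran-2(3H)-one
Product: 15 (Z)-3-benzylidene-6,7-dihydroxy-4-methoxy-5-(3-phenylpropanoyl)-1-benzofuran-2(3H)-one
Conditions: TFA/CH2Cl2 (1:4), 0 °C to rt; volatiles removed under vacuum
Reagents that add atoms: none
Why: Acid-catalysed cleavage of the two aryl methoxymethyl acetals without water or alcohol, so the aryl lactone is not opened; ring A has no free position to capture the methoxymethyl cation and the aryl methyl ether is stable to TFA.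

**Compound list**

1 | 2-hydroxy-4-methoxybenzaldehyde | COc1ccc(C=O)c(O)c1 | starting material
2 | 2-hydroxy-4-methoxyphenyl formate | COc1ccc(OC=O)c(O)c1 | intermediate
3 | 4-methoxybenzene-1,2-diol | COc1ccc(O)c(O)c1 | intermediate
4 | 4-methoxy-1,2-bis(methoxymethoxy)benzene | COCOc1ccc(OC)cc1OCOC | intermediate
5 | 3-phenylpropanal | O=CCCc1ccccc1 | starting material
6 | [6-methoxy-2,3-bis(methoxymethoxy)phenyl]lithium | [Li]c1c(OC)ccc(OCOC)c1OCOC | intermediate
7 | rac-1-[6-methoxy-2,3-bis(methoxymethoxy)phenyl]-3-phenylpropan-1-ol | COCOc1ccc(OC)c(C(O)CCc2ccccc2)c1OCOC | intermediate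
8 | 1-[6-methoxy-2,3-bis(methoxymethoxy)phenyl]-3-phenylpropan-1-one | COCOc1ccc(OC)c(C(=O)CCc2ccccc2)c1OCOC | intermediate
9 | 1-[3-iodo-2-methoxy-5,6-bis(methoxymethoxy)phenyl]-3-phenylpropan-1-one | COCOc1cc(I)c(OC)c(C(=O)CCc2ccccc2)c1OCOC | intermediate
10 | ethyl 3-phenylprop-2-ynoate | CCOC(=O)C#Cc1ccccc1 | starting material
11 | ethyl (E)-3-phenyl-2-(tributylstannyl)prop-2-enoate | CCCC[Sn](CCCC)(CCCC)/C(=C/c1ccccc1)C(=O)OCC | intermediate
12 | ethyl (Z)-2-[2-methoxy-4,5-bis(methoxymethoxy)-3-(3-phenylpropanoyl)phenyl]-3-phenylprop-2-enoate | COc1c(C(=O)CCc2ccccc2)c(OCOC)c(OCOC)cc1/C(=C/c1ccccc1)C(=O)OCC | intermediate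
13 | (Z)-2-[2-methoxy-4,5-bis(methoxymethoxy)-3-(3-phenylpropanoyl)phenyl]-3-phenylprop-2-enoic acid | COc1c(C(=O)CCc2ccccc2)c(OCOC)c(OCOC)cc1/C(=C/c1ccccc1)C(=O)O | intermediate
14 | (Z)-3-benzylidene-4-methoxy-6,7-bis(methoxymethoxy)-5-(3-phenylpropanoyl)-1-benzofuran-2(3H)-one | COc1c(C(=O)CCc2ccccc2)c(OCOC)c(OCOC)c2c1/C(=C/c1ccccc1)C(=O)O2 | intermediate
15 | (Z)-3-benzylidene-6,7-dihydroxy-4-methoxy-5-(3-phenylpropanoyl)-1-benzofuran-2(3H)-one | COc1c(C(=O)CCc2ccccc2)c(O)c(O)c2c1/C(=C/c1ccccc1)C(=O)O2 | target

**Totals**

Total step count: 10. Longest linear sequence: 9 steps (steps 1 to 5 and 7 to 10, from 2-hydroxy-4-methoxybenzaldehyde).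

**Steps most likely to fail**

1. Step 9. Cyclometalation at the C–H bond flanked by a methoxymethoxy group and the acrylate arm may be slow. Palladation of the benzylidene phenyl, acetoxylation, or oxidative degradation of the electron-rich ring by the trivalent iodine oxidant could then take over. The fallback sets out from carbinol 7 and returns at 14; it brings in the fourth oxygen by directed ortho-metalation and closes ring B by ordinary lactonisation.
   - Treating 7 with n-BuLi (2.2 equiv) and TMEDA should give the alkoxide/aryllithium dianion, lithiated ortho to the methoxymethoxy group that still has a free neighbour. Trapping with B(OMe)3 and oxidation with H2O2/NaOH should give rac-4-(1-hydroxy-3-phenylpropyl)-5-methoxy-2,3-bis(methoxymethoxy)phenol F1.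
   - DDQ in dioxane should oxidise the para-hydroxybenzylic alcohol to 1-[4-hydroxy-6-methoxy-2,3-bis(methoxymethoxy)phenyl]-3-phenylpropan-1-one F2.
   - NIS in MeCN should iodinate the single remaining ring position, ortho to the hydroxyl and the methoxy group, giving 1-[4-hydroxy-3-iodo-2-methoxy-5,6-bis(methoxymethoxy)phenyl]-3-phenylpropan-1-one F3.
   - Stille coupling with 11 under the conditions of step 7 should give ethyl (Z)-2-[2-hydroxy-6-methoxy-3,4-bis(methoxymethoxy)-5-(3-phenylpropanoyl)phenyl]-3-phenylprop-2-enoate F4.
   - LiOH should give (Z)-2-[2-hydroxy-6-methoxy-3,4-bis(methoxymethoxy)-5-(3-phenylpropanoyl)phenyl]-3-phenylprop-2-enoic acid F5, which EDC·HCl in CH2Cl2 should close to 14.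

2. Step 7. Transmetalation of the α-ester-substituted alkenylstannane onto an ortho-substituted arylpalladium species may be slow, so protodestannylation, stannane homocoupling or cine substitution could compete. The fallback sets out from 9 and 11 and returns at 12; it reverses the polarity of the partners and uses a Suzuki–Miyaura coupling.
   - Miyaura borylation of 9 (B2pin2, PdCl2(dppf), KOAc, dioxane, 80 °C) should give 1-[2-methoxy-5,6-bis(methoxymethoxy)-3-(4,4,5,5-tetramethyl-1,3,2-dioxaborolan-2-yl)phenyl]-3-phenylpropan-1-one F6.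
   - Iododestannylation of 11 with I2 in CH2Cl2 at 0 °C should give, with retention, ethyl (E)-2-iodo-3-phenylprop-2-enoate F7.
   - Coupling of F6 with F7 (Pd(OAc)2, SPhos, K3PO4, toluene/H2O, 60 °C) should give 12 with the phenyl still cis to the ester.

3. Step 5. The acyl group lowers the nucleophilicity of the ring, so the acid co-catalyst may begin to cleave the methoxymethyl ether next to the ketone. Iodination at the ketone α-carbon or at the other free ring carbon may also compete. The fallback sets out from carbinol 7 and returns at 9; it moves the halogenation ahead of the oxidation so that the substitution runs on a ring without the acyl group and needs no acid. NIS in MeCN at rt should give rac-1-[3-iodo-2-methoxy-5,6-bis(methoxymethoxy)phenyl]-3-phenylpropan-1-ol F8, and IBX in DMSO should then oxidise it to 9.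

**Further compounds**

F1 | step 9 | rac-4-(1-hydroxy-3-phenylpropyl)-5-methoxy-2,3-bis(methoxymethoxy)phenol | COCOc1c(O)cc(OC)c(C(O)CCc2ccccc2)c1OCOC
F2 | step 9 | 1-[4-hydroxy-6-methoxy-2,3-bis(methoxymethoxy)phenyl]-3-phenylpropan-1-one | COCOc1c(O)cc(OC)c(C(=O)CCc2ccccc2)c1OCOC
F3 | step 9 | 1-[4-hydroxy-3-iodo-2-methoxy-5,6-bis(methoxymethoxy)phenyl]-3-phenylpropan-1-one | COCOc1c(O)c(I)c(OC)c(C(=O)CCc2ccccc2)c1OCOC
F4 | step 9 | ethyl (Z)-2-[2-hydroxy-6-methoxy-3,4-bis(methoxymethoxy)-5-(3-phenylpropanoyl)phenyl]-3-phenylprop-2-enoate | COc1c(C(=O)CCc2ccccc2)c(OCOC)c(OCOC)c(O)c1/C(=C/c1ccccc1)C(=O)OCC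
F5 | step 9 | (Z)-2-[2-hydroxy-6-methoxy-3,4-bis(methoxymethoxy)-5-(3-phenylpropanoyl)phenyl]-3-phenylprop-2-enoic acid | COc1c(C(=O)CCc2ccccc2)c(OCOC)c(OCOC)c(O)c1/C(=C/c1ccccc1)C(=O)O
F6 | step 7 | 1-[2-methoxy-5,6-bis(methoxymethoxy)-3-(4,4,5,5-tetramethyl-1,3,2-dioxaborolan-2-yl)phenyl]-3-phenylpropan-1-one | COCOc1cc(B2OC(C)(C)C(C)(C)O2)c(OC)c(C(=O)CCc2ccccc2)c1OCOC
F7 | step 7 | ethyl (E)-2-iodo-3-phenylprop-2-enoate | I/C(=C/c1ccccc1)C(=O)OCC
F8 | step 5 | rac-1-[3-iodo-2-methoxy-5,6-bis(methoxymethoxy)phenyl]-3-phenylpropan-1-ol | COCOc1cc(I)c(OC)c(C(O)CCc2ccccc2)c1OCOC
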